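**Retrosynthetic overview**

1. Numbering: C1 = quaternary fusion carbon (CH3), C2/C3 = ring A CH2, C4 = isopropyl carbinol, C5 = fusion CH, C6 = acyloxy carbon, C7 = CH2, C8(CH3)=C9, C10 = CH2. Ring A = cyclopentane C1–C5, ring B = cycloheptene C1, C5–C10; β = face of the C1 methyl.
2. Feature used: in ring B, C7–C8–C9–C10 is a butadiene oxygenated at C8 (later the C8 methyl alkene). C6–C5–C1 is a three-carbon unit oxygenated at C6 with C1 quaternary, which is the skeleton of an alkoxy(alkenyl)carbene whose alkene lies in ring A.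
3. Key disconnection: C6–C7 and C1–C10, formed by cyclopropanation of 2-(trimethylsiloxy)butadiene with a chromium methoxy(cyclopentenyl)carbene and Cope shift of the cis-divinylcyclopropane. Ring A comes from 3-methylcyclopentenone; ring B is closed second.
4. After the key step: C8 enol silane → triflate → methyl; C6 enol ether → ketone (sets H5) → 6α-ol by hydroxyl-directed reduction; C4 carbinol → ketone → isopropyl addition.
5. Last disconnection: the C6–O ester bond, to the diol and O-silylated p-coumaric acid.

Key step: step 5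

Assumption: 2-(trimethylsiloxy)buta-1,3-diene 10 is taken as a purchased reagent.

**Route**

Step 1
Reactants: 1 3-methylcyclopent-2-en-1-one
Product: 3 2-bromo-3-methylcyclopent-2-en-1-one, via trans-dibromide 2 (not isolated)
Conditions: Br2, CH2Cl2, 0 °C; then Et3N, 0 °C → rt
Reagents that add atoms: bromine, BrBr
Why: Bromine adds across the enone alkene and triethylamine then removes HBr from the dibromide with loss of the acidic α-hydrogen (bromination–dehydrobromination of an enone), which places bromine on the α-carbon, the future C5.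

Step 2
Reactants: 3 2-bromo-3-methylcyclopent-2-en-1-one
Product: 4 (S)-2-bromo-3-methylcyclopent-2-en-1-ol
Conditions: (R)-2-methyl-CBS-oxazaborolidine (10 mol%), BH3·SMe2, THF, –20 °C; MeOH quench
Reagents that add atoms: none
Why: Corey–Bakshi–Shibata reduction, in which the ketone binds the oxazaborolidine–borane complex with the bromoalkene arm in the position of the large group, so that the (R)-catalyst delivers hydride to the face that gives the (S)-alcohol, the future temporary C4 stereocentre.

Step 3
Reactants: 4 (S)-2-bromo-3-methylcyclopent-2-en-1-ol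
Product: 5 (S)-[(2-bromo-3-methylcyclopent-2-en-1-yl)oxy](tert-butyl)dimethylsilane
Conditions: TBSCl, imidazole, DMF, rt
Reagents that add atoms: tert-butyldimethylsilyl chloride, CC(C)(C)[Si](C)(C)Cl
Why: Standard silylation of a secondary allylic alcohol, which installs the bulky group that later shields the β face of ring A.

Step 4
Reactants: 5 (S)-[(2-bromo-3-methylcyclopent-2-en-1-yl)oxy](tert-butyl)dimethylsilane; 6 chromium hexacarbonyl Cr(CO)6
Product: 9 pentacarbonyl{methoxy[(5S)-5-(tert-butyldimethylsilyloxy)-2-methylcyclopent-1-en-1-yl]methylidene}chromium, via vinyllithium 7 (not isolated), via lithium acylchromate 8 (not isolated)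
Conditions: t-BuLi (2.0 equiv), Et2O, –78 °C; Cr(CO)6, Et2O, –78 → 0 °C; Me3OBF4, CH2Cl2, 0 °C
Reagents that add atoms: trimethyloxonium tetrafluoroborate, C[O+](C)C.F[B-](F)(F)F
Why: Fischer carbene synthesis, in which bromine–lithium exchange gives the vinyllithium, this adds to a CO ligand of Cr(CO)6 (the CO carbon becomes C6) to give the acylchromate, and O-methylation with the oxonium salt gives the methoxycarbene complex of zerovalent chromium without touching the stereocentre.

Step 5
Reactants: 9 pentacarbonyl{methoxy[(5S)-5-(tert-butyldimethylsilyloxy)-2-methylcyclopent-1-en-1-yl]methylidene}chromium; 10 2-(trimethylsiloxy)buta-1,3-diene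
Product: 12 ring A/B diene with 4β-OTBS; C5=C6 methyl enol ether; C8=C9 trimethylsilyl enol ether; 1β-methyl, via cis-divinylcyclopropane 11 (not isolated)
Conditions: 10 (4 equiv), THF, 80 °C, sealed tube, Ar; filtration through Et3N-deactivated SiO2
Reagents that add atoms: none
Why: On heating, 9 loses CO and the electron-rich C7=C8 enol silane bond of 10 binds zerovalent chromium with its nucleophilic CH2 terminus (C7) on the carbene carbon C6, and the chromacyclobutane collapses to cyclopropane 11 (C6–C7 and C6–C8 formed), the closest known reaction type being the cyclopropanation of 2-oxygenated and 2-aminated butadienes by alkoxy(alkenyl)carbene complexes of chromium followed by divinylcyclopropane rearrangement, applied here to an alkene terminus that is fully substituted. The cis-divinylcyclopropane then undergoes a Cope [3,3] shift through a boat transition state in which C1–C10 forms as C6–C8 breaks, so ring B is closed by sigmatropic expansion of the three-membered ring to the seven-membered ring and emerges with the C5=C6 methyl enol ether and the C8=C9 enol silane. The trans cyclopropane and the unreactive cis diastereomer can reopen at the C6–C8 bond, which is weakened by two oxygen donors and two vinyl groups, and so drain through the reactive isomer. The only new stereocentre, C1, is controlled by the C4 silyl ether: in the boat the C8–C9–C10 arm must lie over one face of the cyclopentene directly beside C4, the β face is blocked by OTBS, and C10 therefore bonds to the α face (C1 methyl β). The step needs cyclopropanation to beat Diels–Alder addition, which the tetrasubstituted and twisted carbene alkene secures by being a poor dienophile, and it needs attack at C7=C8 and not at C9=C10, which the siloxy donor secures. The methyl group on C1 points into the boat and raises the Cope barrier, which is why the mixture is held at 80 °C until 11 is consumed.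

Step 6
Reactants: 12 ring A/B diene with 4β-OTBS; C5=C6 methyl enol ether; C8=C9 trimethylsilyl enol ether
Product: 14 C8 enol triflate (C8=C9) with 4β-OTBS; C5=C6 methyl enol ether, via lithium enolate 13 (not isolated)
Conditions: MeLi (1.05 equiv), THF, 0 °C → rt; PhNTf2, –78 °C → rt
Reagents that add atoms: N-phenylbis(trifluoromethanesulfonimide), O=S(=O)(N(c1ccccc1)S(=O)(=O)C(F)(F)F)C(F)(F)F
Why: MeLi attacks the trimethylsilyl group and releases the C8=C9 lithium enolate regiospecifically (silyl enol ether cleavage in the absence of a proton source), and O-triflation with PhNTf2 fixes that double-bond position while the TBS ether and the methyl enol ether are inert.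

Step 7
Reactants: 14 C8 enol triflate with 4β-OTBS; C5=C6 methyl enol ether
Product: 15 C8-methyl diene with 4β-OTBS; C5=C6 methyl enol ether; C8(CH3)=C9
Conditions: MeZnCl, Pd(PPh3)4 (5 mol%), THF, 50 °C
Reagents that add atoms: methylzinc chloride, C[Zn]Cl
Why: Negishi cross-coupling, in which the enol triflate adds oxidatively to zerovalent palladium, methyl is transferred from zinc and reductive elimination gives the C8 methyl group on the unchanged C8=C9 alkene.

Step 8
Reactants: 15 C8-methyl diene with 4β-OTBS; C5=C6 methyl enol ether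
Product: 16 trans-fused C6 ketone with 4β-OTBS; 5α-H
Conditions: HCl (0.5 M aq.), THF, 0 °C, short contact; NaHCO3 quench
Reagents that add atoms: water, O
Why: Acid-catalysed enol ether hydrolysis, whose rate-limiting protonation at C5 should occur from the α face because the β face is covered by the C4 silyl ether and the C1 methyl group, so that the trans-fused ketone (H5 α) forms under kinetic control, while cold dilute acid and a short contact time guard against C5 epimerisation, loss of the silanol and migration of the C8=C9 bond.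

Step 9
Reactants: 16 trans-fused C6 ketone with 4β-OTBS; 5α-H
Product: 17 β-hydroxy ketone with 4β-OH; 5α-H; C6 ketone
Conditions: HF·pyridine, pyridine, THF, 0 °C → rt
Reagents that add atoms: none
Why: Fluoride-mediated cleavage of the silyl ether under buffered, non-basic conditions, which frees the C4 hydroxyl without retro-aldol cleavage, dehydration or C5 epimerisation of the β-hydroxy ketone.

Step 10
Reactants: 17 β-hydroxy ketone with 4β-OH; 5α-H; C6 ketone
Product: 18 diol with 4β-OH; 5α-H; 6α-OH
Conditions: Me4NBH(OAc)3, AcOH/MeCN (1:1), –30 °C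
Reagents that add atoms: none
Why: Saksena–Evans hydroxyl-directed reduction, in which the C4 hydroxyl exchanges onto boron and, being held on the β face cis to the C5–C6 bond by the trans ring fusion, delivers hydride intramolecularly to the β face of the C6 carbonyl, which sets the 6α-hydroxyl (H6 β, anti to H5).

Step 11
Reactants: 18 diol with 4β-OH; 5α-H; 6α-OH
Product: 19 mono-silyl ether with 4β-OH; 6α-OTBS
Conditions: TBSCl (1.1 equiv), imidazole, DMF, 0 °C
Reagents that add atoms: tert-butyldimethylsilyl chloride, CC(C)(C)[Si](C)(C)Cl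
Why: Site-selective silylation, which should take the equatorial C6 hydroxyl because the C4 hydroxyl is pseudo-axial on ring A and 1,3-syn to the C1 methyl group.

Step 12
Reactants: 19 mono-silyl ether with 4β-OH; 6α-OTBS
Product: 20 C4 ketone with 5α-H; 6α-OTBS
Conditions: Pr4N[RuO4] (5 mol%), NMO, 4 Å MS, CH2Cl2, rt
Reagents that add atoms: none
Why: Ley–Griffith oxidation of the remaining secondary alcohol under near-neutral conditions, which gives the C4 ketone without epimerising C5 or eliminating the β-silyloxy group.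

Step 13
Reactants: 20 C4 ketone with 5α-H; 6α-OTBS
Product: 21 tertiary alcohol with 4β-OH; 4α-isopropyl; 5α-H; 6α-OTBS
Conditions: iPrMgCl, LaCl3·2LiCl, THF, 0 °C
Reagents that add atoms: isopropylmagnesium chloride, CC(C)[Mg]Cl
Why: Lanthanum-promoted Grignard 1,2-addition, in which LaCl3·2LiCl activates the hindered ketone and suppresses enolisation and β-hydride reduction, and the isopropyl group enters from the α face, trans to the C5–C6 branch and away from the syn-axial C1 methyl group, which sets C4 with hydroxyl β and isopropyl α.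

Step 14
Reactants: 21 tertiary alcohol with 4β-OH; 4α-isopropyl; 6α-OTBS
Product: 22 (3R,3aS,4S,8aR)-6,8a-dimethyl-3-(propan-2-yl)-1,2,3,3a,4,5,8,8a-octahydroazulene-3,4-diol
Conditions: TBAF, THF, rt → 40 °C
Reagents that add atoms: none
Why: Fluoride cleavage of the secondary silyl ether, to which the tertiary alcohol and the alkene are inert.

Step 15
Reactants: 23 p-coumaric acid
Product: 25 (E)-3-[4-(tert-butyldimethylsilyloxy)phenyl]prop-2-enoic acid, via bis-silyl derivative 24 (not isolated)
Conditions: TBSCl (2.3 equiv), imidazole, DMF, rt; then AcOH, THF/H2O, rt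
Reagents that add atoms: tert-butyldimethylsilyl chloride, CC(C)(C)[Si](C)(C)Cl
Why: Silylation of both the phenol and the carboxylic acid followed by selective hydrolysis of the much more labile silyl ester, which leaves the aryl silyl ether and the E alkene unchanged.

Step 16
Reactants: 22 diol with 4β-OH (tertiary); 6α-OH; 25 (E)-3-[4-(tert-butyldimethylsilyloxy)phenyl]prop-2-enoic acid
Product: 26 C6 ester of 22 with O-TBS-protected p-coumaric acid
Conditions: DCC, DMAP, CH2Cl2, rt
Reagents that add atoms: none
Why: Steglich esterification, which acylates only the secondary C6 hydroxyl because the C4 carbinol is tertiary and flanked by the isopropyl group, with retention at C6 since the C–O bond is not broken.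

Step 17
Reactants: 26 C6 ester of 22 with O-TBS-protected p-coumaric acid
Product: 27 target CNP0265426.1
Conditions: TBAF, AcOH, THF, 0 °C
Reagents that add atoms: none
Why: Buffered fluoride removes the aryl silyl ether, which is far more labile than an alkyl silyl ether, without cleaving the cinnamate ester or disturbing the tertiary alcohol.

**Compound list**

1 | 3-methylcyclopent-2-en-1-one | CC1=CC(=O)CC1 | starting material
2 | (±)-trans-2,3-dibromo-3-methylcyclopentan-1-one (one enantiomer drawn) | C[C@@]1(Br)CCC(=O)[C@H]1Br | intermediate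
3 | 2-bromo-3-methylcyclopent-2-en-1-one | CC1=C(Br)C(=O)CC1 | intermediate
4 | (S)-2-bromo-3-methylcyclopent-2-en-1-ol | BrC1=C(C)CC[C@@H]1O | intermediate
5 | (S)-[(2-bromo-3-methylcyclopent-2-en-1-yl)oxy](tert-butyl)dimethylsilane | BrC1=C(C)CC[C@@H]1O[Si](C)(C)C(C)(C)C | intermediate
6 | chromium hexacarbonyl, Cr(CO)6 | O=C=[Cr](=C=O)(=C=O)(=C=O)(=C=O)=C=O | starting material
7 | [(5S)-5-(tert-butyldimethylsilyloxy)-2-methylcyclopent-1-en-1-yl]lithium | [Li]C1=C(C)CC[C@@H]1O[Si](C)(C)C(C)(C)C | intermediate
8 | lithium pentacarbonyl{[(5S)-5-(tert-butyldimethylsilyloxy)-2-methylcyclopent-1-en-1-yl]carbonyl}chromate | [Li+].[O-]C(=[Cr](=C=O)(=C=O)(=C=O)(=C=O)=C=O)C1=C(C)CC[C@@H]1O[Si](C)(C)C(C)(C)C | intermediate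
9 | pentacarbonyl{methoxy[(5S)-5-(tert-butyldimethylsilyloxy)-2-methylcyclopent-1-en-1-yl]methylidene}chromium | COC(=[Cr](=C=O)(=C=O)(=C=O)(=C=O)=C=O)C1=C(C)CC[C@@H]1O[Si](C)(C)C(C)(C)C | intermediate
10 | 2-(trimethylsiloxy)buta-1,3-diene | C=CC(=C)O[Si](C)(C)C | starting material
11 | 1-methoxy-1-[(5S)-5-(tert-butyldimethylsilyloxy)-2-methylcyclopent-1-en-1-yl]-2-(trimethylsiloxy)-2-vinylcyclopropane, cyclopentenyl and vinyl cis, vinyl arm on the α face | CO[C@@]1(C2=C(C)CC[C@@H]2O[Si](C)(C)C(C)(C)C)C[C@]1(O[Si](C)(C)C)C=C | intermediate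
12 | 3-(tert-butyldimethylsilyloxy)-4-methoxy-8a-methyl-6-(trimethylsilyloxy)-1,2,3,5,8,8a-hexahydroazulene (4β-OTBS, C5=C6–OMe, C8(OTMS)=C9, 1β-CH3) | C[Si](C)(C)OC1=CC[C@@]2(C)CC[C@H](O[Si](C)(C)C(C)(C)C)C2=C(OC)C1 | intermediate
13 | lithium enolate of 12 (C8–OLi, C8=C9) | [Li]OC1=CC[C@@]2(C)CC[C@H](O[Si](C)(C)C(C)(C)C)C2=C(OC)C1 | intermediate
14 | 3-(tert-butyldimethylsilyloxy)-4-methoxy-8a-methyl-1,2,3,5,8,8a-hexahydroazulen-6-yl trifluoromethanesulfonate (4β-OTBS, 1β-CH3) | O=S(=O)(OC1=CC[C@@]2(C)CC[C@H](O[Si](C)(C)C(C)(C)C)C2=C(OC)C1)C(F)(F)F | intermediate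
15 | 3-(tert-butyldimethylsilyloxy)-4-methoxy-6,8a-dimethyl-1,2,3,5,8,8a-hexahydroazulene (4β-OTBS, 1β-CH3) | CC1=CC[C@@]2(C)CC[C@H](O[Si](C)(C)C(C)(C)C)C2=C(OC)C1 | intermediate
16 | 3-(tert-butyldimethylsilyloxy)-6,8a-dimethyl-2,3,3a,5,8,8a-hexahydroazulen-4(1H)-one (4β-OTBS, 5α-H, 1β-CH3, trans-fused) | CC1=CC[C@@]2(C)CC[C@H](O[Si](C)(C)C(C)(C)C)[C@@H]2C(=O)C1 | intermediate
17 | 3-hydroxy-6,8a-dimethyl-2,3,3a,5,8,8a-hexahydroazulen-4(1H)-one (4β-OH, 5α-H, 1β-CH3) | CC1=CC[C@@]2(C)CC[C@H](O)[C@@H]2C(=O)C1 | intermediate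
18 | 6,8a-dimethyl-1,2,3,3a,4,5,8,8a-octahydroazulene-3,4-diol (4β-OH, 5α-H, 6α-OH, 1β-CH3) | CC1=CC[C@@]2(C)CC[C@H](O)[C@@H]2[C@@H](O)C1 | intermediate
19 | 4-(tert-butyldimethylsilyloxy)-6,8a-dimethyl-1,2,3,3a,4,5,8,8a-octahydroazulen-3-ol (4β-OH, 6α-OTBS) | CC1=CC[C@@]2(C)CC[C@H](O)[C@@H]2[C@@H](O[Si](C)(C)C(C)(C)C)C1 | intermediate
20 | 4-(tert-butyldimethylsilyloxy)-6,8a-dimethyl-1,3a,4,5,8,8a-hexahydroazulen-3(2H)-one (5α-H, 6α-OTBS, 1β-CH3) | CC1=CC[C@@]2(C)CCC(=O)[C@@H]2[C@@H](O[Si](C)(C)C(C)(C)C)C1 | intermediate
21 | 4-(tert-butyldimethylsilyloxy)-6,8a-dimethyl-3-(propan-2-yl)-1,2,3,3a,4,5,8,8a-octahydroazulen-3-ol (4β-OH, 4α-isopropyl, 5α-H, 6α-OTBS) | CC1=CC[C@@]2(C)CC[C@@](O)(C(C)C)[C@@H]2[C@@H](O[Si](C)(C)C(C)(C)C)C1 | intermediate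
22 | (3R,3aS,4S,8aR)-6,8a-dimethyl-3-(propan-2-yl)-1,2,3,3a,4,5,8,8a-octahydroazulene-3,4-diol | CC1=CC[C@@]2(C)CC[C@@](O)(C(C)C)[C@@H]2[C@@H](O)C1 | intermediate
23 | p-coumaric acid, (E)-3-(4-hydroxyphenyl)prop-2-enoic acid | O=C(O)/C=C/c1ccc(O)cc1 | starting material
24 | tert-butyldimethylsilyl (E)-3-[4-(tert-butyldimethylsilyloxy)phenyl]prop-2-enoate | CC(C)(C)[Si](C)(C)OC(=O)/C=C/c1ccc(O[Si](C)(C)C(C)(C)C)cc1 | intermediate
25 | (E)-3-[4-(tert-butyldimethylsilyloxy)phenyl]prop-2-enoic acid | O=C(O)/C=C/c1ccc(O[Si](C)(C)C(C)(C)C)cc1 | intermediate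
26 | (3R,3aS,4S,8aR)-3-hydroxy-6,8a-dimethyl-3-(propan-2-yl)-1,2,3,3a,4,5,8,8a-octahydroazulen-4-yl (E)-3-[4-(tert-butyldimethylsilyloxy)phenyl]prop-2-enoate | CC1=CC[C@@]2(C)CC[C@@](O)(C(C)C)[C@@H]2[C@@H](OC(=O)/C=C/c2ccc(O[Si](C)(C)C(C)(C)C)cc2)C1 | intermediate
27 | (3R,3aS,4S,8aR)-3-hydroxy-6,8a-dimethyl-3-(propan-2-yl)-1,2,3,3a,4,5,8,8a-octahydroazulen-4-yl (E)-3-(4-hydroxyphenyl)prop-2-enoate | CC1=CC[C@@]2(C)CC[C@@](O)(C(C)C)[C@@H]2[C@@H](OC(=O)/C=C/c2ccc(O)cc2)C1 | target

**Step count**

Total: 17 steps. Longest linear sequence: 16 steps (steps 1–14, 16 and 17, from 3-methylcyclopent-2-en-1-one); step 15 prepares the acid partner.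

**Steps most likely to fail, with fallbacks**

Step 5 (key step). Three processes may go wrong:
- Diels–Alder addition of the diene to the carbene-activated alkene, or another collapse of the chromacyclobutane, may outrun cyclopropanation.
- The Cope shift may stall because the C1 methyl points into the boat.
- The C4 silyl ether may discriminate the two cyclopentene faces poorly.

The fallback forms the same two bonds by an anionic route, the Brook rearrangement-mediated (3+4) annulation of an acylsilane with a dienolate. It sets out from vinyllithium 7, which is acylated with morpholine-4-carbonyl chloride to give the morpholine amide F1. PhMe2SiLi in THF at –78 °C converts this into the acylsilane F2. Diene 10 and MeLi give lithium buta-1,3-dien-2-olate F3, whose CH2 terminus adds to the acylsilane carbonyl at –78 °C (C6–C7). A silyl shift from carbon to oxygen, cyclopropanolate closure onto the C8 carbonyl and an anionic oxy-Cope shift (C1–C10) should then give the ring B lithium enolate F4. This is trapped in the same flask with PhNTf2 as the C8 enol triflate F5, which carries a dimethylphenylsilyl enol ether at C6. Negishi methylation as in step 7 gives the C8 methyl compound F6. Cold dilute acid hydrolyses its silyl enol ether with α-face protonation at C5 as in step 8, and the route is rejoined at ketone 16.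

Step 13. Enolisation of ketone 20 toward C5, followed by loss of the C6 silyloxy group, or β-hydride reduction by the secondary Grignard reagent may take the place of addition. The fallback sets out from 20 and uses an sp2 nucleophile. Isopropenylmagnesium bromide with LaCl3·2LiCl in THF should add from the same α face to give the isopropenyl carbinol F7. Hydrogenation with RhCl(PPh3)3 and H2 in benzene then saturates the 1,1-disubstituted alkene and leaves the trisubstituted C8=C9 alkene, and the route is rejoined at 21.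

Step 11. Discrimination between the two secondary hydroxyls may be insufficient, with silylation at C4 or at both oxygens. The fallback sets out from ketol 17 and differentiates the oxygens in the reduction itself. Evans–Tishchenko reduction (SmI2 30 mol%, PhCHO, THF, –10 °C) delivers hydride from the C4-bound hemiacetal to the β face of C6 and leaves the C4 oxygen acylated, giving the hydroxy benzoate F8. TBSOTf and 2,6-lutidine give the silyl ether benzoate F9. DIBAL-H at –78 °C removes the benzoate, and the route is rejoined at 19.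

**Further compounds**

F1 | step 5 | [(5S)-5-(tert-butyldimethylsilyloxy)-2-methylcyclopent-1-en-1-yl](morpholin-4-yl)methanone | O=C(N1CCOCC1)C1=C(C)CC[C@@H]1O[Si](C)(C)C(C)(C)C
F2 | step 5 | [(5S)-5-(tert-butyldimethylsilyloxy)-2-methylcyclopent-1-en-1-yl][dimethyl(phenyl)silyl]methanone | C[Si](C)(c1ccccc1)C(=O)C1=C(C)CC[C@@H]1O[Si](C)(C)C(C)(C)C
F3 | step 5 | lithium buta-1,3-dien-2-olate | [Li]OC(=C)C=C
F4 | step 5 | ring B lithium enolate (C8–OLi, C8=C9) with 4β-OTBS, C5=C6 dimethylphenylsilyl enol ether and 1β-CH3 | [Li]OC1=CC[C@@]2(C)CC[C@H](O[Si](C)(C)C(C)(C)C)C2=C(O[Si](C)(C)c3ccccc3)C1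
F5 | step 5 | C8 enol triflate with 4β-OTBS and C5=C6 dimethylphenylsilyl enol ether | O=S(=O)(OC1=CC[C@@]2(C)CC[C@H](O[Si](C)(C)C(C)(C)C)C2=C(O[Si](C)(C)c3ccccc3)C1)C(F)(F)F
F6 | step 5 | C8 methyl compound with 4β-OTBS and C5=C6 dimethylphenylsilyl enol ether | CC1=CC[C@@]2(C)CC[C@H](O[Si](C)(C)C(C)(C)C)C2=C(O[Si](C)(C)c3ccccc3)C1
F7 | step 13 | 4-(tert-butyldimethylsilyloxy)-6,8a-dimethyl-3-(prop-1-en-2-yl)-1,2,3,3a,4,5,8,8a-octahydroazulen-3-ol (4β-OH, 4α-isopropenyl, 5α-H, 6α-OTBS) | CC1=CC[C@@]2(C)CC[C@@](O)(C(C)=C)[C@@H]2[C@@H](O[Si](C)(C)C(C)(C)C)C1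
F8 | step 11 | 4-hydroxy-6,8a-dimethyl-1,2,3,3a,4,5,8,8a-octahydroazulen-3-yl benzoate (4β-OBz, 5α-H, 6α-OH) | CC1=CC[C@@]2(C)CC[C@H](OC(=O)c3ccccc3)[C@@H]2[C@@H](O)C1
F9 | step 11 | 4-(tert-butyldimethylsilyloxy)-6,8a-dimethyl-1,2,3,3a,4,5,8,8a-octahydroazulen-3-yl benzoate (4β-OBz, 5α-H, 6α-OTBS) | CC1=CC[C@@]2(C)CC[C@H](OC(=O)c3ccccc3)[C@@H]2[C@@H](O[Si](C)(C)C(C)(C)C)C1
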